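The readings are simulated for an exercise.

| flask | substrate | remark | time |
|---|---|---|---|
| blue | 1.9 M | the very flask that is asked about, followed so far |  |
| amber | 1.3 M | run made earlier |  |
| flask | 1.9 M |  | 1.5 h |

| run | time / min | substrate / % | target / % |
|---|---|---|---|
| blue | 1.33 | 8.4 | 13.8 |
| blue | 2.50 | 3.6 | 6.4 |
| blue | 4.00 | 2.4 | 2.4 |
| blue | 6.00 | 1.2 | 1.1 |
| blue | 10.0 | 1.0 | 2.3 |
| blue | 20.0 | 1.5 | 0.8 |
| amber | 10.0 | 2.0 | 1.8 |
| amber | 20.0 | 1.9 | 3.2 |
| amber | 30.0 | 2.7 | 2.5 |
| amber | 40.0 | 1.7 | 1.8 |
| amber | 50.0 | 1.9 | 1.8 |
| amber | 60.0 | 1.5 | 2.0 |

(each reading ± 0.5 percentage points)

- the numbers in the tables scatter by 0.5 percentage points (one standard deviation)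
- the reaction counts as stopped when no species that holds the substrate changes by six tenths of a point or more over the second half of the time

- the state of affairs at 1.5 h: stopped, and by what, or still going (forward and back rates have come level / it is still moving)
- how much of the substrate has reacted by 1.5 h
- how much target there is at 1.5 h, in percent of the substrate charged
- how much isomer of the product there is at 1.5 h, in percent of the substrate charged

**Two clocks.** As the chemist following the blue flask I wrote the balance of the substrate, the one charge: taking substrate, target and isomer of the product to add up to what was charged, the unmeasured isomer is what the pair of substrate and target has lost, and the question is whether that pair stops falling within the asked 1.5 h. In the blue run the pair read 22.2% at 1.33 min and 10.0% at 2.50 min, which I read, with the scatter of those readings, as a half-life of 1.02 min. The settling count, the asked time over that half-life, is 88.5. In the amber run the pair read 3.80% at 10.0 min and 3.50% at 60.0 min, so I took the fall to end above zero, and because that half-life is far shorter than the asked time, I expected the asked flask to be level long before its reading, under thermodynamic control.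

**The forecast.** The forecast, on readings that “then stay flat”, gave the verdict "forward and back rates have come level", with conversion 98.7%, target 1.5% and, by mass balance, isomer of the product 97.2%.

**The flask.** At 1.5 h the flask gave the same verdict, "forward and back rates have come level", with conversion 98.3%, target 2.15% and isomer of the product 96.2%.

    substrate ⇌ target (K = 1.30, k = 0.101 /s)
    substrate ⇌ isomer of the product (K = 58.3, k = 0.0465 /s)

**Count again.** At 0.150 h, a count of 8.82, the flask already held substrate 1.65% and target 2.15%, the same as at 1.50 h. The neighbouring flask, with the same charge but read at 6.0 h, has a count of 353, and it held substrate 1.65%, target 2.15% and isomer of the product 96.2%.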